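**Plan**

- Retrosynthesis cuts, in order: the two phenolic O–benzyl bonds; the two CH2OH groups back to methyl esters; both C3–CO2Me and C4–CO2Me bonds at once (to a C3=C4 alkene, CO and MeOH); then the C5–aryl and C2–aryl bonds in turn (to 2,3-dihydrofuran and one aryl triflate).
- Forward: the oxygen ring is bought as 2,3-dihydrofuran and no ring is formed. Aryl goes on C2 (Heck), aryl on C5 (Heck), the two ester carbons on C3/C4 (oxidative dicarbonylation with in-pot epimerisation), then ester reduction and debenzylation.
- Enabling feature: both CH2OH carbons sit on the adjacent ring carbons C3 and C4 of the tetrahydrofuran (O1, C2 to C5), and the C2 axis through O1 and the C3–C4 midpoint of the trans-2,5-diaryl-2,5-dihydrofuran makes the two faces of its C3=C4 alkene equivalent.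
- Stereochemistry: C2 (R) from the chiral Pd–BINAP catalyst; C5 (R) from trans substrate control reinforced by a matched Pd–PHOX catalyst; C3 and C4 from syn addition to homotopic faces followed by thermodynamic epimerisation to the all-trans array dictated by C2 and C5.

Key step: step 5

Assumption: the phenols are carried as benzyl ethers so that the last step is a neutral hydrogenolysis (the p-hydroxybenzylic ether centres C2/C5 of the target are acid-labile), and the ligand antipodes named are those expected to give the (R) centres by analogy with aryl triflate arylations of unsubstituted 2,3-dihydrofuran; the antipode would be used if the sense proved opposite.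

**Route**

Step 1
Reactants: 1 4-(benzyloxy)-3-methoxybenzaldehyde
Product: 3 4-(benzyloxy)-3-methoxyphenol, via 4-(benzyloxy)-3-methoxyphenyl formate 2 (not isolated)
Conditions: mCPBA, CH2Cl2, 0 °C to rt; aq. NaHCO3 wash; then K2CO3 (cat.), EtOH, rt
Reagents that add atoms: mCPBA (3-chloroperoxybenzoic acid), O=C(OO)c1cccc(Cl)c1
Why: Baeyer–Villiger (Dakin-type) oxidation of the electron-rich benzaldehyde proceeds by aryl migration to the formate 2, whose mild ethanolysis releases the phenol while the benzyl and methyl ethers are untouched.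

Step 2
Reactants: 3 4-(benzyloxy)-3-methoxyphenol
Product: 4 4-(benzyloxy)-3-methoxyphenyl trifluoromethanesulfonate
Conditions: Tf2O, pyridine, CH2Cl2, 0 °C
Reagents that add atoms: triflic anhydride, O=S(=O)(OS(=O)(=O)C(F)(F)F)C(F)(F)F
Why: O-sulfonylation of a phenol with triflic anhydride and pyridine is routine and provides the aryl triflate required for cationic-pathway Heck chemistry.

Step 3
Reactants: 4 4-(benzyloxy)-3-methoxyphenyl trifluoromethanesulfonate; 5 2,3-dihydrofuran (5 equiv)
Product: 6 (R)-2-[4-(benzyloxy)-3-methoxyphenyl]-2,3-dihydrofuran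
Conditions: Pd(OAc)2 (3 mol %), (R)-BINAP (6 mol %), 1,8-bis(dimethylamino)naphthalene, benzene, 40 °C; chromatography on Et3N-treated silica
Reagents that add atoms: none
Why: Enantioselective Mizoroki–Heck arylation of the cyclic enol ether by the cationic aryl–Pd(BINAP) triflate pathway: the aryl group adds to the oxygen-bearing alkene carbon, β-hydride elimination and re-insertion walk the double bond to the 2,3-dihydro isomer, and the (R) centre is set by enantioface selection at the chiral catalyst, the minor 2,5-dihydro regioisomer being removed by chromatography.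

Step 4
Reactants: 6 (R)-2-[4-(benzyloxy)-3-methoxyphenyl]-2,3-dihydrofuran; 4 4-(benzyloxy)-3-methoxyphenyl trifluoromethanesulfonate (1.2 equiv)
Product: 7 (2R,5R)-2,5-bis[4-(benzyloxy)-3-methoxyphenyl]-2,5-dihydrofuran
Conditions: Pd2(dba)3 (2.5 mol %), (S)-t-Bu-PHOX (6 mol %), i-Pr2NEt, THF, 70 °C
Reagents that add atoms: none
Why: Second Mizoroki–Heck arylation at the remaining O–CH= carbon: the aryl–Pd adds anti to the C2 aryl group (substrate control, reinforced by the matched PHOX ligand, which sets C5 as R and whose hydride complex releases the alkene without re-insertion so that the C3=C4 bond stays in place), and any (S)-6 is expected to end mainly in the separable meso cis isomer.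

Step 5
Reactants: 7 (2R,5R)-2,5-bis[4-(benzyloxy)-3-methoxyphenyl]-2,5-dihydrofuran; 8 carbon monoxide; 9 methanol
Product: 11 dimethyl (2R,3R,4R,5R)-2,5-bis[4-(benzyloxy)-3-methoxyphenyl]tetrahydrofuran-3,4-dicarboxylate (all-trans), via dimethyl (2R,3S,4R,5R)-2,5-bis[4-(benzyloxy)-3-methoxyphenyl]tetrahydrofuran-3,4-dicarboxylate (3,4-cis) 10 (not isolated)
Conditions: Pd(TFA)2 (5 mol %), N,N′-bis(2,6-dimethylphenyl)butane-2,3-diimine (5.5 mol %), p-benzoquinone (1.5 equiv), CO (4 bar), MeOH/THF 7:1, 20 °C; then vent, NaOMe (excess over the hydroquinone), MeOH, 0 °C to rt, AcOH quench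
Reagents that add atoms: carbon monoxide (8), [C-]#[O+]; methanol (9), CO
Why: A Pd(II)–CO2Me species formed from Pd(II), CO and MeOH adds syn across C3=C4, CO inserts into the new C–Pd bond with retention and methanolysis of the acyl–Pd releases the cis-3,4-diester 10, after which benzoquinone returns Pd(0) to Pd(II). The closest known reaction type is the syn-specific Pd(II)/benzoquinone bis(alkoxycarbonylation) of 1,2-disubstituted and cyclic alkenes to succinates, followed by alkoxide epimerisation of an ester α-centre. No ring is closed; the two new bonds are C3–CO2Me and C4–CO2Me. Because the C2 axis of 7 makes the two alkene faces homotopic and both alkene carbons receive the same group, either face and either insertion regiochemistry lead to the single diester 10, in which only the C3 ester is cis to its aryl neighbour; methoxide then inverts C3 through the ester enolate to the all-trans diester 11, the thermodynamic minimum fixed by the C2 and C5 aryl groups, which also defines C4. The step needs carbonylation to outrun β-hydride elimination and ionisation of the doubly benzylic allylic C–O bonds: CO pressure and the chelating diimine keep Pd coordinatively saturated, benzoquinone keeps Pd(0) low, no sulfonic acid co-catalyst is added, and the base treatment is short and cold to limit retro-oxa-Michael ring opening.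

Step 6
Reactants: 11 dimethyl (2R,3R,4R,5R)-2,5-bis[4-(benzyloxy)-3-methoxyphenyl]tetrahydrofuran-3,4-dicarboxylate
Product: 12 [(2R,3S,4S,5R)-2,5-bis[4-(benzyloxy)-3-methoxyphenyl]tetrahydrofuran-3,4-diyl]dimethanol
Conditions: LiAlH4, THF, 0 °C to rt; Fieser work-up
Reagents that add atoms: none
Why: Lithium aluminium hydride reduction of both methyl esters to primary alcohols is faster than enolisation and leaves the aryl benzyl ethers and the ring ether untouched, so all four stereocentres are carried through (the descriptors at C3/C4 change only by CIP priority).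

Step 7
Reactants: 12 [(2R,3S,4S,5R)-2,5-bis[4-(benzyloxy)-3-methoxyphenyl]tetrahydrofuran-3,4-diyl]dimethanol
Product: 13 (+)-neoolivil, [(2R,3S,4S,5R)-2,5-bis(4-hydroxy-3-methoxyphenyl)tetrahydrofuran-3,4-diyl]dimethanol
Conditions: H2 (1 atm), 10 % Pd/C, EtOAc/EtOH, rt
Reagents that add atoms: none
Why: Catalytic hydrogenolysis of phenolic benzyl ethers under neutral conditions is much faster than cleavage of the secondary dialkyl benzylic C–O bonds of the ring and avoids the acid under which the p-hydroxybenzylic centres C2/C5 of the product could epimerise.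

**Compound list**

1 | 4-(benzyloxy)-3-methoxybenzaldehyde | COc1cc(C=O)ccc1OCc1ccccc1 | starting material
2 | 4-(benzyloxy)-3-methoxyphenyl formate | COc1cc(OC=O)ccc1OCc1ccccc1 | intermediate
3 | 4-(benzyloxy)-3-methoxyphenol | COc1cc(O)ccc1OCc1ccccc1 | intermediate
4 | 4-(benzyloxy)-3-methoxyphenyl trifluoromethanesulfonate | COc1cc(OS(=O)(=O)C(F)(F)F)ccc1OCc1ccccc1 | intermediate
5 | 2,3-dihydrofuran | C1CC=CO1 | starting material
6 | (R)-2-[4-(benzyloxy)-3-methoxyphenyl]-2,3-dihydrofuran | COc1cc([C@@H]2OC=CC2)ccc1OCc1ccccc1 | intermediate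
7 | (2R,5R)-2,5-bis[4-(benzyloxy)-3-methoxyphenyl]-2,5-dihydrofuran | COc1cc([C@@H]2O[C@@H](c3ccc(OCc4ccccc4)c(OC)c3)C=C2)ccc1OCc1ccccc1 | intermediate
8 | carbon monoxide | [C-]#[O+] | starting material
9 | methanol | CO | starting material
10 | dimethyl (2R,3S,4R,5R)-2,5-bis[4-(benzyloxy)-3-methoxyphenyl]tetrahydrofuran-3,4-dicarboxylate (2,3-cis, 3,4-cis, 4,5-trans) | COc1cc([C@@H]2O[C@@H](c3ccc(OCc4ccccc4)c(OC)c3)[C@H](C(=O)OC)[C@@H]2C(=O)OC)ccc1OCc1ccccc1 | intermediate
11 | dimethyl (2R,3R,4R,5R)-2,5-bis[4-(benzyloxy)-3-methoxyphenyl]tetrahydrofuran-3,4-dicarboxylate (all-trans) | COc1cc([C@@H]2O[C@@H](c3ccc(OCc4ccccc4)c(OC)c3)[C@H](C(=O)OC)[C@H]2C(=O)OC)ccc1OCc1ccccc1 | intermediate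
12 | [(2R,3S,4S,5R)-2,5-bis[4-(benzyloxy)-3-methoxyphenyl]tetrahydrofuran-3,4-diyl]dimethanol | COc1cc([C@@H]2O[C@@H](c3ccc(OCc4ccccc4)c(OC)c3)[C@H](CO)[C@H]2CO)ccc1OCc1ccccc1 | intermediate
13 | (+)-neoolivil, [(2R,3S,4S,5R)-2,5-bis(4-hydroxy-3-methoxyphenyl)tetrahydrofuran-3,4-diyl]dimethanol | COc1cc([C@@H]2O[C@@H](c3ccc(O)c(OC)c3)[C@H](CO)[C@H]2CO)ccc1O | target

**Step count**

Total steps: 7. Longest linear sequence: 7 steps (1 → 3 → 4 → 6 → 7 → 11 → 12 → 13); triflate 4 is used in steps 3 and 4.

**Steps most likely to fail, with fallbacks**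

Step 5 (oxidative dicarbonylation and epimerisation). Possible failure modes:
- β-hydride elimination or double-bond migration after the first insertion;
- acid- or Pd(0)-induced ionisation of the doubly benzylic allylic ether;
- sluggish insertion at the hindered alkene, or dehydrogenation to the furan;
- retro-oxa-Michael ring opening during the methoxide treatment.

The fallback sets out from 7, returns at 12, and replaces carbonylation by a ketene cycloaddition that adds the same two carbons suprafacially. Dichloroketene (Cl3CCOCl, Zn–Cu, POCl3, Et2O) should add to the C3=C4 bond to give the cis-fused 7,7-dichloro-2,4-diaryl-3-oxabicyclo[3.2.0]heptan-6-one F1; either face gives the same adduct, and the CCl2 carbon is expected on the less hindered ring carbon, whose neighbouring aryl is trans. Zinc with NH4Cl in methanol should remove both chlorines to give the cis-fused 2,4-diaryl-3-oxabicyclo[3.2.0]heptan-6-one F2. Kinetic enolisation at the methylene (KHMDS, THF, −78 °C) and hydroxylation with 2-(phenylsulfonyl)-3-phenyloxaziridine should give the 7-hydroxy ketone F3. Lead tetraacetate in MeOH/benzene should cleave the ketol C–C bond to methyl (2R,3S,4R,5R)-4-formyl-2,5-diaryltetrahydrofuran-3-carboxylate F4 (3,4-cis). Sodium methoxide in methanol at 0 °C should equilibrate both α-centres to the all-trans methyl (2R,3R,4R,5R)-4-formyl-2,5-diaryltetrahydrofuran-3-carboxylate F5. Lithium aluminium hydride then reduces aldehyde and ester together to 12. The orientation of the ketene is of no consequence for this symmetric diol.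

Step 4 (second Heck arylation). Possible failure modes:
- Pd–H re-insertion walking the double bond toward C2, which would erase that stereocentre;
- incomplete trans selectivity;
- slow oxidative addition of the electron-rich triflate.

The fallback sets out from 1, returns at 7, and builds the dihydrofuran by ring-closing metathesis. Horner–Wadsworth–Emmons olefination of 1 with triethyl phosphonoacetate (NaH, THF) should give ethyl (E)-3-[4-(benzyloxy)-3-methoxyphenyl]acrylate F6. DIBAL reduction should give (E)-3-[4-(benzyloxy)-3-methoxyphenyl]prop-2-en-1-ol F7, and methyl chloroformate with pyridine its methyl carbonate F8. Separately, enantioselective vinylzinc addition to 1 with a chiral amino-alcohol ligand should give (R)-1-[4-(benzyloxy)-3-methoxyphenyl]prop-2-en-1-ol F9. Iridium–phosphoramidite-catalysed, branched-selective allylic etherification of F8 with the copper(I) alkoxide of F9 should give the (R,R)-bis{1-[4-(benzyloxy)-3-methoxyphenyl]prop-2-en-1-yl} ether F10, the new centre being set by the catalyst. Ring-closing metathesis (Grubbs second-generation catalyst, CH2Cl2, 40 °C) then closes 7 with loss of ethylene and without touching either stereocentre.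

Step 3 (enantioselective Heck arylation). Possible failure modes:
- erosion of enantioselectivity with an electron-rich aryl triflate;
- unfavourable partition between the 2,3- and 2,5-dihydro regioisomers;
- slow oxidative addition, and hydrolysis of the enol ether on purification.

The fallback sets out from 1, returns at 6, and forms the ring by cycloisomerisation. Catalytic enantioselective propargylation of 1 with allenylboronic acid pinacol ester (chiral phosphoric acid or copper–bisphosphine catalysis) should give (R)-1-[4-(benzyloxy)-3-methoxyphenyl]but-3-yn-1-ol F11. Endo-selective cycloisomerisation through the metal vinylidene (Mo(CO)6, Et3N, Et2O, hν) should give enol ether 6 with the carbinol centre untouched.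

**Further compounds**

F1 | step 5 | cis-fused 2,4-bis[4-(benzyloxy)-3-methoxyphenyl]-7,7-dichloro-3-oxabicyclo[3.2.0]heptan-6-one (aryl-bearing carbons as in 7; carbonyl carbon on the ring carbon whose neighbouring aryl is cis to the four-membered ring) | COc1cc([C@@H]2O[C@@H](c3ccc(OCc4ccccc4)c(OC)c3)[C@@H]5C(Cl)(Cl)C(=O)[C@H]25)ccc1OCc1ccccc1
F2 | step 5 | cis-fused 2,4-bis[4-(benzyloxy)-3-methoxyphenyl]-3-oxabicyclo[3.2.0]heptan-6-one | COc1cc([C@@H]2O[C@@H](c3ccc(OCc4ccccc4)c(OC)c3)[C@@H]5CC(=O)[C@H]25)ccc1OCc1ccccc1
F3 | step 5 | cis-fused 2,4-bis[4-(benzyloxy)-3-methoxyphenyl]-7-hydroxy-3-oxabicyclo[3.2.0]heptan-6-one (carbinol centre undefined) | COc1cc([C@@H]2O[C@@H](c3ccc(OCc4ccccc4)c(OC)c3)[C@@H]5C(O)C(=O)[C@H]25)ccc1OCc1ccccc1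
F4 | step 5 | methyl (2R,3S,4R,5R)-2,5-bis[4-(benzyloxy)-3-methoxyphenyl]-4-formyltetrahydrofuran-3-carboxylate (3,4-cis) | COc1cc([C@@H]2O[C@@H](c3ccc(OCc4ccccc4)c(OC)c3)[C@H](C=O)[C@@H]2C(=O)OC)ccc1OCc1ccccc1
F5 | step 5 | methyl (2R,3R,4R,5R)-2,5-bis[4-(benzyloxy)-3-methoxyphenyl]-4-formyltetrahydrofuran-3-carboxylate (all-trans) | COc1cc([C@@H]2O[C@@H](c3ccc(OCc4ccccc4)c(OC)c3)[C@H](C=O)[C@H]2C(=O)OC)ccc1OCc1ccccc1
F6 | step 4 | ethyl (E)-3-[4-(benzyloxy)-3-methoxyphenyl]acrylate | CCOC(=O)/C=C/c1ccc(OCc2ccccc2)c(OC)c1
F7 | step 4 | (E)-3-[4-(benzyloxy)-3-methoxyphenyl]prop-2-en-1-ol | OC/C=C/c1ccc(OCc2ccccc2)c(OC)c1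
F8 | step 4 | (E)-3-[4-(benzyloxy)-3-methoxyphenyl]allyl methyl carbonate | COC(=O)OC/C=C/c1ccc(OCc2ccccc2)c(OC)c1
F9 | step 4 | (R)-1-[4-(benzyloxy)-3-methoxyphenyl]prop-2-en-1-ol | COc1cc([C@H](O)C=C)ccc1OCc1ccccc1
F10 | step 4 | (R,R)-bis{1-[4-(benzyloxy)-3-methoxyphenyl]prop-2-en-1-yl} ether | COc1cc([C@@H](C=C)O[C@H](C=C)c2ccc(OCc3ccccc3)c(OC)c2)ccc1OCc1ccccc1
F11 | step 3 | (R)-1-[4-(benzyloxy)-3-methoxyphenyl]but-3-yn-1-ol | COc1cc([C@H](O)CC#C)ccc1OCc1ccccc1
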